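**Retrosynthetic overview**
1. Target 36 ⇐ trimer ketone 35 by NaBH4 reduction of the lower C4 ketone (last stereocentre); 35 ⇐ 33 by methanolysis of a temporary carbonate and hydrogenolysis.
2. 33 ⇐ cyclic enol carbonate 24 + mixed acetal 30 by an acid-catalysed formal [4+2] (oxa-Povarov) that makes C2–C3 and C4–C4a of the upper pyran ring and its three stereocentres. Enabling feature: C2/O1/C8a/C4a of the upper C-ring map onto an O-aryl oxocarbenium ion, and upper C3=C4 can be held as a Z-enol carbonate in a seven-membered ring (O3–C(=O)–O7) fused to C6/C7 of the middle A-ring, whose O1 (para to C6) stabilises the C4 cation.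
3. 24 ⇐ 18 by Stille vinylation at C6, desilylation of O7, vinyl carbonate formation and ring-closing metathesis.
4. 18 ⇐ 15 + 6 by Friedel–Crafts formation of the C4(middle)–C6(lower) bond, with the lower ketone masked as a dithiolane.
5. 15 and 6 ⇐ (2R,3R)-fustin. Ring order: the lower and middle pyran rings come with fustin, then the temporary dioxepinone ring, then the upper pyran ring.

Key step: step 17

Remark on the chemistry: (2R,3R)-fustin is taken as a commercial natural product. The sense of induction of the chiral acid in step 17 cannot be deduced from precedent; the acid is used as whichever antipode delivers the upper-unit configuration of the target.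

**Route**

Step 1
Reactants: 1 (2R,3R)-fustin; 2 benzyl bromide
Product: 3 (2R,3R)-7-benzyloxy-2-[3,4-bis(benzyloxy)phenyl]-3-hydroxychroman-4-one
Conditions: BnBr (3.3 equiv), K2CO3, DMF, rt, N2
Reagents that add atoms: benzyl bromide, BrCc1ccccc1
Why: Williamson etherification of the three phenols, which are far more acidic than the secondary 3-OH, so that the alcohol stays free and no stereocentre is touched.

Step 2
Reactants: 3; 4 ethane-1,2-dithiol
Product: 5 (2R,3R)-7-benzyloxy-2-[3,4-bis(benzyloxy)phenyl]spiro[chromane-4,2'-[1,3]dithiolan]-3-ol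
Conditions: HS(CH2)2SH, BF3·OEt2, CH2Cl2, 0 °C to rt
Reagents that add atoms: ethane-1,2-dithiol, SCCS
Why: Lewis-acid dithioketalization of the aryl ketone removes the electron-withdrawing carbonyl, so that the A-ring becomes a resorcinol-type nucleophile for step 9 while C4 cannot ionize.

Step 3
Reactants: 5; 2 benzyl bromide
Product: 6 (2R,3R)-3,7-bis(benzyloxy)-2-[3,4-bis(benzyloxy)phenyl]spiro[chromane-4,2'-[1,3]dithiolane]
Conditions: NaH, BnBr, Bu4NI (cat.), DMF, 0 °C to rt
Reagents that add atoms: benzyl bromide, BrCc1ccccc1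
Why: Williamson etherification of the secondary alkoxide, which is safe here because the base-sensitive ketone is masked.

Step 4
Reactants: 1 (2R,3R)-fustin; 7 dichlorodiphenylmethane
Product: 8 (2R,3R)-2-(2,2-diphenyl-1,3-benzodioxol-5-yl)-3,7-dihydroxychroman-4-one
Conditions: Ph2CCl2, K2CO3, MeCN, rt, N2; dilute acid work-up
Reagents that add atoms: dichlorodiphenylmethane, ClC(Cl)(c1ccccc1)c1ccccc1
Why: catechol-selective ketalization, since only the 1,2-diphenol can close the five-membered benzodioxole and any acyclic mixed ketal at O7 is hydrolysed on work-up.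

Step 5
Reactants: 8; 9 chlorotriisopropylsilane
Product: 10 (2R,3R)-2-(2,2-diphenyl-1,3-benzodioxol-5-yl)-3-hydroxy-7-(triisopropylsilyloxy)chroman-4-one
Conditions: TIPSCl, imidazole, DMF, 0 °C to rt
Reagents that add atoms: chlorotriisopropylsilane, CC(C)[Si](Cl)(C(C)C)C(C)C
Why: silylation of the phenol, which is much faster than that of the hindered, hydrogen-bonded secondary alcohol, marks O7 of the future middle unit for later release.

Step 6
Reactants: 10; 11 2-benzyloxy-1-methylpyridinium triflate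
Product: 12 (2R,3R)-3-benzyloxy-2-(2,2-diphenyl-1,3-benzodioxol-5-yl)-7-(triisopropylsilyloxy)chroman-4-one
Conditions: 2-benzyloxy-1-methylpyridinium triflate, MgO, PhCF3, 85 °C
Reagents that add atoms: 2-benzyloxy-1-methylpyridinium triflate, C[n+]1ccccc1OCc1ccccc1.[O-]S(=O)(=O)C(F)(F)F
Why: neutral thermal benzyl transfer (benzylation with a 2-benzyloxypyridinium salt) avoids the base-induced ring opening and epimerization of the dihydroflavonol.

Step 7
Reactants: 12
Product: 13 (2R,3S,4R)-3-benzyloxy-2-(2,2-diphenyl-1,3-benzodioxol-5-yl)-7-(triisopropylsilyloxy)chroman-4-ol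
Conditions: NaBH4, THF/MeOH 4:1, 0 °C
Reagents that add atoms: none
Why: borohydride reduction of the aryl ketone; the configuration at C4 is of no consequence because C4 is ionized in step 9.

Step 8
Reactants: 13; 14 N-bromosuccinimide
Product: 15 (2R,3S,4R)-3-benzyloxy-6-bromo-2-(2,2-diphenyl-1,3-benzodioxol-5-yl)-7-(triisopropylsilyloxy)chroman-4-ol
Conditions: NBS, CH2Cl2, −78 to −20 °C, dark
Reagents that add atoms: N-bromosuccinimide, O=C1CCC(=O)N1Br
Why: electrophilic aromatic bromination at C6, which is para to O1 and ortho to O7, whereas C8 is shielded between two oxygens and the B-ring has only one para donor; the bromide is the later coupling handle and blocks self-condensation in step 9.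

Step 9
Reactants: 15; 6
Product: 16 dimer bromide dithiolane: middle unit (6-bromo, 7-OTIPS, 3-OBn, diphenylmethylene ketal; 2,3-trans-3,4-trans) bonded through C4 (4α) to C6 of lower unit 6
Conditions: 6 (3 equiv), BF3·OEt2, CH2Cl2, −40 to 0 °C
Reagents that add atoms: none
Why: Friedel–Crafts alkylation by the flavan-4-yl cation; C6 of 6 (para to O1, unhindered) should attack anti to the 3-benzyloxy group, which sets the middle C4 as 3,4-trans (4α), and the only other strong arene nucleophile, the A-ring of 15, is blocked by bromine.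

Step 10
Reactants: 16; 17 water
Product: 18 dimer bromide ketone (as 16, lower C4 = ketone)
Conditions: MeI (excess), NaHCO3, MeCN/THF/H2O, 45 °C
Reagents that add atoms: water, O
Why: alkylative hydrolysis of the dithiolane (S-methylation, thionium ion, hydration) under near-neutral conditions returns the ketone, which from here on protects the lower C4 against ionization.

Step 11
Reactants: 18; 19 tributyl(vinyl)stannane
Product: 20 6-vinyl dimer (as 18, vinyl in place of bromine)
Conditions: Pd[P(t-Bu)3]2 (cat.), toluene, 80 °C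
Reagents that add atoms: tributyl(vinyl)stannane, C=C[Sn](CCCC)(CCCC)CCCC
Why: Stille cross-coupling under neutral conditions, with an electron-rich bulky phosphine for the hindered, electron-rich aryl bromide; silyl ether, ketone and benzyl ethers are inert.

Step 12
Reactants: 20
Product: 21 7-hydroxy-6-vinyl dimer (middle O7 free)
Conditions: TBAF, AcOH (1:1), THF, 0 °C
Reagents that add atoms: none
Why: fluoride cleavage of the aryl silyl ether, buffered with acetic acid so that the α-benzyloxy ketone is not enolized.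

Step 13
Reactants: 21; 22 vinyl chloroformate
Product: 23 6-vinyl dimer 7-O-(vinyl carbonate)
Conditions: vinyl chloroformate, pyridine, CH2Cl2, −20 to 0 °C
Reagents that add atoms: vinyl chloroformate, C=COC(Cl)=O
Why: O-acylation of the only free hydroxyl (a phenol) by a chloroformate.

Step 14
Reactants: 23
Product: 24 cyclic enol carbonate: middle A-ring fused at C6/C7 to a 1,3-dioxepin-2-one ring (C7–O–C(=O)–O–CH=CH–C6, Z)
Conditions: Mo(=CHCMe2Ph)(=N-2,6-i-Pr2C6H3)[OCMe(CF3)2]2 (20 mol %), benzene, 50 °C, argon purge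
Reagents that add atoms: none
Why: Proposed new method: ring-closing metathesis in which the molybdenum alkylidene initiates at the styrene and the resulting arylidene closes onto the vinyl carbonate through a metallacyclobutane with loss of ethene, the seven-membered ring allowing only the Z-alkene; the closest known reaction type is RCM of acyclic enol ethers with terminal alkenes under the same molybdenum alkylidene, and molybdenum is chosen because O-acyl vinyl groups convert ruthenium benzylidenes into unreactive acyloxycarbenes.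

Step 15
Reactants: 25 3,4-bis(benzyloxy)benzaldehyde; 26 trimethyl orthoformate
Product: 27 3,4-bis(benzyloxy)benzaldehyde dimethyl acetal
Conditions: HC(OMe)3, TsOH (cat.), MeOH, rt; Et3N quench
Reagents that add atoms: trimethyl orthoformate, COC(OC)OC
Why: acid-catalysed acetalization driven by the orthoformate as dehydrating agent.

Step 16
Reactants: 27; 28 3-(benzyloxy)phenol
Product: 30 racemic mixed acetal 1-[(3-benzyloxyphenoxy)(methoxy)methyl]-3,4-bis(benzyloxy)benzene, via alpha-chloro ether 29 (not isolated)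
Conditions: AcCl (1.05 equiv), CH2Cl2, 0 °C to rt; then 28, i-Pr2NEt, CH2Cl2, −40 to 0 °C; basic alumina
Reagents that add atoms: none
Why: acetal-to-α-chloro-ether exchange with acetyl chloride followed by O-alkylation of the phenol through the oxocarbenium ion (the chemistry of alkoxymethyl ether formation), with the hindered amine keeping the medium basic so that O- and not C-alkylation occurs.

Step 17
Reactants: 24; 30
Product: 33 carbonate-bridged protected trimer (upper pyran ring formed; upper 2,3-trans-3,4-cis; O3 of the upper unit and O7 of the middle unit joined by C=O), via O-aryl oxocarbenium ion 31 (not isolated), via benzylic cation 32 (not isolated)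
Conditions: 3,3'-bis(2,4,6-triisopropylphenyl)-1,1'-binaphthyl-2,2'-diyl N-(trifluoromethylsulfonyl)phosphoramide (10 mol %; the antipode that gives 33), 5 Å molecular sieves, toluene, −40 °C, 30 (1.3 equiv) added over 4 h
Reagents that add atoms: none
Why: Proposed new method: the acid ionizes acetal 30 to the O-aryl oxocarbenium ion 31 (a cationic 2-oxadiene C2=O1–C8a=C4a), C3 of the enol carbonate of 24 adds to C2 to give the para-alkoxybenzylic cation 32, and C4 is captured by the aryl ether ring para to its benzyloxy group; the closest known reaction is the acid-promoted oxa-Povarov reaction of aryl acetals with styrenes and cycloalkenes, which has not been run on an enol carbonate or under a chiral acid. The single new ring, the upper pyran, closes by a formal [4+2] cycloaddition whose second bond is a 6-endo Friedel–Crafts closure. Regioselectivity is needed at both partners: the alkene should react at C3 because only the C4 cation is stabilised (O1 of the middle A-ring is para, whereas O3 is acylated and a poor donor), and the arene should close para to OBn rather than at the hindered position between its two oxygens. C4 is set cis to O3 by the substrate, because the Z-alkene is held in the seven-membered carbonate ring and the flattened cation 32 can be reached by the tethered arene only on the face that already carries C2 (suprafacial addition). C2 is set trans to O3 by the exo approach that keeps the B-ring away from the fused carbonate and middle A-ring and by chair-like closure with a pseudo-equatorial aryl group. The choice between the two alkene faces, which fixes the absolute configuration of the upper unit relative to the remote centres of 24, is left to the chiral counter-anion of ion pair 31.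

Step 18
Reactants: 33
Product: 34 protected trimer diol (upper 3-OH and middle 7-OH free; eight benzyl ethers, diphenylmethylene ketal and lower ketone intact)
Conditions: K2CO3 (0.5 equiv), MeOH/THF 2:1, 0 °C to rt
Reagents that add atoms: none
Why: base-catalysed transesterification (methanolysis) of the aryl alkyl carbonate; kept cold and short so that the α-benzyloxy ketone of the lower unit is not enolized.

Step 19
Reactants: 34
Product: 35 fisetinidol-(4β→6)-fisetinidol-(4α→6)-fustin (free phenolic trimer, lower C4 ketone)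
Conditions: H2 (1 atm), Pd(OH)2/C, THF/MeOH 1:1, rt
Reagents that add atoms: none
Why: hydrogenolysis of the eight benzyl ethers and of the diphenylmethylene ketal; the ketone keeps the lower C4 from benzylic hydrogenolysis, which is why the reduction is placed after this step.

Step 20
Reactants: 35
Product: 36 target: (2R,3S,4S)-upper, (2R,3S,4R)-middle and (2R,3S,4R)-lower unit, fisetinidol-(4β→6)-fisetinidol-(4α→6)-mollisacacidin
Conditions: NaBH4, MeOH, 0 °C, argon; AcOH to pH 6
Reagents that add atoms: none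
Why: borohydride reduction of the aryl ketone, with hydride expected to add cis to the C3 hydroxyl as in the reduction of 2,3-trans-dihydroflavonols such as fustin to 2,3-trans-3,4-trans-flavan-3,4-diols, which sets the lower C4.

**Compound list**

1 | (2R,3R)-fustin | c1cc2c(cc1O)O[C@H](c1ccc(O)c(O)c1)[C@@H](O)C2=O | starting material
2 | benzyl bromide | BrCc1ccccc1 | starting material
3 | (2R,3R)-7-benzyloxy-2-[3,4-bis(benzyloxy)phenyl]-3-hydroxychroman-4-one | c1cc2c(cc1OCc1ccccc1)O[C@H](c1ccc(OCc3ccccc3)c(OCc3ccccc3)c1)[C@@H](O)C2=O | intermediate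
4 | ethane-1,2-dithiol | SCCS | starting material
5 | (2R,3R)-7-benzyloxy-2-[3,4-bis(benzyloxy)phenyl]spiro[chromane-4,2'-[1,3]dithiolan]-3-ol | c1cc2c(cc1OCc1ccccc1)O[C@H](c1ccc(OCc3ccccc3)c(OCc3ccccc3)c1)[C@@H](O)C23SCCS3 | intermediate
6 | (2R,3R)-3,7-bis(benzyloxy)-2-[3,4-bis(benzyloxy)phenyl]spiro[chromane-4,2'-[1,3]dithiolane] | c1cc2c(cc1OCc1ccccc1)O[C@H](c1ccc(OCc3ccccc3)c(OCc3ccccc3)c1)[C@@H](OCc1ccccc1)C23SCCS3 | intermediate
7 | dichlorodiphenylmethane | ClC(Cl)(c1ccccc1)c1ccccc1 | starting material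
8 | (2R,3R)-2-(2,2-diphenyl-1,3-benzodioxol-5-yl)-3,7-dihydroxychroman-4-one | c1cc2c(cc1O)O[C@H](c1ccc3OC(c4ccccc4)(c4ccccc4)Oc3c1)[C@@H](O)C2=O | intermediate
9 | chlorotriisopropylsilane | CC(C)[Si](Cl)(C(C)C)C(C)C | starting material
10 | (2R,3R)-2-(2,2-diphenyl-1,3-benzodioxol-5-yl)-3-hydroxy-7-(triisopropylsilyloxy)chroman-4-one | c1cc2c(cc1O[Si](C(C)C)(C(C)C)C(C)C)O[C@H](c1ccc3OC(c4ccccc4)(c4ccccc4)Oc3c1)[C@@H](O)C2=O | intermediate
11 | 2-benzyloxy-1-methylpyridinium triflate | C[n+]1ccccc1OCc1ccccc1.[O-]S(=O)(=O)C(F)(F)F | starting material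
12 | (2R,3R)-3-benzyloxy-2-(2,2-diphenyl-1,3-benzodioxol-5-yl)-7-(triisopropylsilyloxy)chroman-4-one | c1cc2c(cc1O[Si](C(C)C)(C(C)C)C(C)C)O[C@H](c1ccc3OC(c4ccccc4)(c4ccccc4)Oc3c1)[C@@H](OCc1ccccc1)C2=O | intermediate
13 | (2R,3S,4R)-3-benzyloxy-2-(2,2-diphenyl-1,3-benzodioxol-5-yl)-7-(triisopropylsilyloxy)chroman-4-ol | c1cc2c(cc1O[Si](C(C)C)(C(C)C)C(C)C)O[C@H](c1ccc3OC(c4ccccc4)(c4ccccc4)Oc3c1)[C@@H](OCc1ccccc1)[C@@H]2O | intermediate
14 | N-bromosuccinimide | O=C1CCC(=O)N1Br | starting material
15 | (2R,3S,4R)-3-benzyloxy-6-bromo-2-(2,2-diphenyl-1,3-benzodioxol-5-yl)-7-(triisopropylsilyloxy)chroman-4-ol | Brc1cc2c(cc1O[Si](C(C)C)(C(C)C)C(C)C)O[C@H](c1ccc3OC(c4ccccc4)(c4ccccc4)Oc3c1)[C@@H](OCc1ccccc1)[C@@H]2O | intermediate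
16 | dimer bromide dithiolane (middle unit 4α→6 lower unit) | Brc1cc2c(cc1O[Si](C(C)C)(C(C)C)C(C)C)O[C@H](c1ccc3OC(c4ccccc4)(c4ccccc4)Oc3c1)[C@@H](OCc1ccccc1)[C@@H]2c1cc2c(cc1OCc1ccccc1)O[C@H](c1ccc(OCc3ccccc3)c(OCc3ccccc3)c1)[C@@H](OCc1ccccc1)C23SCCS3 | intermediate
17 | water | O | starting material
18 | dimer bromide ketone | Brc1cc2c(cc1O[Si](C(C)C)(C(C)C)C(C)C)O[C@H](c1ccc3OC(c4ccccc4)(c4ccccc4)Oc3c1)[C@@H](OCc1ccccc1)[C@@H]2c1cc2c(cc1OCc1ccccc1)O[C@H](c1ccc(OCc3ccccc3)c(OCc3ccccc3)c1)[C@@H](OCc1ccccc1)C2=O | intermediate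
19 | tributyl(vinyl)stannane | C=C[Sn](CCCC)(CCCC)CCCC | starting material
20 | 6-vinyl dimer (7-OTIPS) | C=Cc1cc2c(cc1O[Si](C(C)C)(C(C)C)C(C)C)O[C@H](c1ccc3OC(c4ccccc4)(c4ccccc4)Oc3c1)[C@@H](OCc1ccccc1)[C@@H]2c1cc2c(cc1OCc1ccccc1)O[C@H](c1ccc(OCc3ccccc3)c(OCc3ccccc3)c1)[C@@H](OCc1ccccc1)C2=O | intermediate
21 | 7-hydroxy-6-vinyl dimer | C=Cc1cc2c(cc1O)O[C@H](c1ccc3OC(c4ccccc4)(c4ccccc4)Oc3c1)[C@@H](OCc1ccccc1)[C@@H]2c1cc2c(cc1OCc1ccccc1)O[C@H](c1ccc(OCc3ccccc3)c(OCc3ccccc3)c1)[C@@H](OCc1ccccc1)C2=O | intermediate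
22 | vinyl chloroformate | C=COC(Cl)=O | starting material
23 | 6-vinyl dimer 7-O-(vinyl carbonate) | C=Cc1cc2c(cc1OC(=O)OC=C)O[C@H](c1ccc3OC(c4ccccc4)(c4ccccc4)Oc3c1)[C@@H](OCc1ccccc1)[C@@H]2c1cc2c(cc1OCc1ccccc1)O[C@H](c1ccc(OCc3ccccc3)c(OCc3ccccc3)c1)[C@@H](OCc1ccccc1)C2=O | intermediate
24 | cyclic enol carbonate (1,3-dioxepin-2-one fused to C6/C7 of the middle A-ring) | O=C1OC=Cc3cc2c(cc3O1)O[C@H](c1ccc3OC(c4ccccc4)(c4ccccc4)Oc3c1)[C@@H](OCc1ccccc1)[C@@H]2c1cc2c(cc1OCc1ccccc1)O[C@H](c1ccc(OCc3ccccc3)c(OCc3ccccc3)c1)[C@@H](OCc1ccccc1)C2=O | intermediate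
25 | 3,4-bis(benzyloxy)benzaldehyde | O=Cc1ccc(OCc2ccccc2)c(OCc2ccccc2)c1 | starting material
26 | trimethyl orthoformate | COC(OC)OC | starting material
27 | 3,4-bis(benzyloxy)benzaldehyde dimethyl acetal | COC(OC)c1ccc(OCc2ccccc2)c(OCc2ccccc2)c1 | intermediate
28 | 3-(benzyloxy)phenol | Oc1cccc(OCc2ccccc2)c1 | starting material
29 | racemic 1-[chloro(methoxy)methyl]-3,4-bis(benzyloxy)benzene (not isolated) | COC(Cl)c1ccc(OCc2ccccc2)c(OCc2ccccc2)c1 | intermediate
30 | racemic 1-[(3-benzyloxyphenoxy)(methoxy)methyl]-3,4-bis(benzyloxy)benzene | COC(Oc1cccc(OCc2ccccc2)c1)c1ccc(OCc2ccccc2)c(OCc2ccccc2)c1 | intermediate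
31 | O-(3-benzyloxyphenyl) oxocarbenium ion of 25 (not isolated) | c1ccccc1COc1cccc(c1)[O+]=Cc1ccc(OCc2ccccc2)c(OCc2ccccc2)c1 | intermediate
32 | benzylic cation at upper C4 after C2–C3 bond formation (not isolated) | c1ccccc1COc1cccc(c1)O[C@H](c1ccc(OCc3ccccc3)c(OCc3ccccc3)c1)[C@@H](OC6=O)[CH+]c1cc2c(cc1O6)O[C@H](c1ccc3OC(c4ccccc4)(c4ccccc4)Oc3c1)[C@@H](OCc1ccccc1)[C@@H]2c1cc2c(cc1OCc1ccccc1)O[C@H](c1ccc(OCc3ccccc3)c(OCc3ccccc3)c1)[C@@H](OCc1ccccc1)C2=O | intermediate
33 | carbonate-bridged protected trimer | c1ccccc1COc1ccc2c(c1)O[C@H](c1ccc(OCc3ccccc3)c(OCc3ccccc3)c1)[C@@H](OC6=O)[C@H]2c1cc2c(cc1O6)O[C@H](c1ccc3OC(c4ccccc4)(c4ccccc4)Oc3c1)[C@@H](OCc1ccccc1)[C@@H]2c1cc2c(cc1OCc1ccccc1)O[C@H](c1ccc(OCc3ccccc3)c(OCc3ccccc3)c1)[C@@H](OCc1ccccc1)C2=O | intermediate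
34 | protected trimer diol (upper 3-OH, middle 7-OH free) | c1ccccc1COc1ccc2c(c1)O[C@H](c1ccc(OCc3ccccc3)c(OCc3ccccc3)c1)[C@@H](O)[C@H]2c1cc2c(cc1O)O[C@H](c1ccc3OC(c4ccccc4)(c4ccccc4)Oc3c1)[C@@H](OCc1ccccc1)[C@@H]2c1cc2c(cc1OCc1ccccc1)O[C@H](c1ccc(OCc3ccccc3)c(OCc3ccccc3)c1)[C@@H](OCc1ccccc1)C2=O | intermediate
35 | fisetinidol-(4β→6)-fisetinidol-(4α→6)-fustin | Oc1ccc2c(c1)O[C@H](c1ccc(O)c(O)c1)[C@@H](O)[C@H]2c1cc2c(cc1O)O[C@H](c1ccc(O)c(O)c1)[C@@H](O)[C@@H]2c1cc2c(cc1O)O[C@H](c1ccc(O)c(O)c1)[C@@H](O)C2=O | intermediate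
36 | CNP0255184.1, fisetinidol-(4β→6)-fisetinidol-(4α→6)-mollisacacidin | Oc1ccc2c(c1)O[C@H](c1ccc(O)c(O)c1)[C@@H](O)[C@H]2c1cc2c(cc1O)O[C@H](c1ccc(O)c(O)c1)[C@@H](O)[C@@H]2c1cc2c(cc1O)O[C@H](c1ccc(O)c(O)c1)[C@@H](O)[C@@H]2O | target

**Step count and risks**

Total step count: 20. Longest linear sequence: 15 steps (steps 4 to 14 and 17 to 20, from fustin).

Steps most likely to fail:

1. Step 17 (Proposed new method). What may go wrong: addition of the oxocarbenium ion to the wrong alkene carbon or the wrong alkene face, endo instead of exo approach, proton loss from the cation before ring closure, and self-condensation of the acetal through its electron-rich aryloxy ring.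

2. Step 14 (Proposed new method). What may go wrong: deactivation of the alkylidene by the O-acyl vinyl group and intermolecular metathesis of the styrene. Fallback with known chemistry (the classical flavan-4-yl cation coupling): it sets out from 18 and 15. Radical debromination of 18 (Bu3SnH, AIBN, toluene, 80 °C) gives the C6-unsubstituted dimer ketone F1, whose only activated arene position is C6 of the middle A-ring because the lower A-ring is deactivated by its ketone. Friedel–Crafts alkylation of F1 with the cation from 15 (BF3·OEt2, CH2Cl2, −40 to 0 °C) should give both C4 epimers of the new upper unit, and the 3,4-cis epimer, the bromo trimer F2, is separated by chromatography. TBAF/AcOH gives the bis-phenol F3, and hydrogenolysis in the presence of Et3N (H2, Pd(OH)2/C), which also removes the aryl bromide, brings the route back at compound 35.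

3. Step 9. What may go wrong: incomplete facial selectivity at C4, proton loss from the cation to a flav-3-ene, and loss of the silyl ether under BF3. Fallback (thiophilic, acid-free generation of the cation instead of Lewis-acid ionization of the alcohol): it sets out from 15, which is converted with phenylmethanethiol and acetic acid into the 4-benzylthio ether F4 (mixture at C4). Activation of F4 with AgBF4 in THF at 0 °C in the presence of 6 and 2,6-di-tert-butylpyridine then forms the same C4–C6 bond and comes back to the route at compound 16.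

**Further compounds**

F1 | step 14 | C6-unsubstituted dimer ketone | c1cc2c(cc1O[Si](C(C)C)(C(C)C)C(C)C)O[C@H](c1ccc3OC(c4ccccc4)(c4ccccc4)Oc3c1)[C@@H](OCc1ccccc1)[C@@H]2c1cc2c(cc1OCc1ccccc1)O[C@H](c1ccc(OCc3ccccc3)c(OCc3ccccc3)c1)[C@@H](OCc1ccccc1)C2=O
F2 | step 14 | 3,4-cis bromo trimer (upper 6-bromo, two silyl ethers) | CC(C)[Si](C(C)C)(C(C)C)Oc1c(Br)cc2c(c1)O[C@H](c1ccc3OC(c4ccccc4)(c4ccccc4)Oc3c1)[C@@H](OCc1ccccc1)[C@H]2c1cc2c(cc1O[Si](C(C)C)(C(C)C)C(C)C)O[C@H](c1ccc3OC(c4ccccc4)(c4ccccc4)Oc3c1)[C@@H](OCc1ccccc1)[C@@H]2c1cc2c(cc1OCc1ccccc1)O[C@H](c1ccc(OCc3ccccc3)c(OCc3ccccc3)c1)[C@@H](OCc1ccccc1)C2=O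
F3 | step 14 | bromo trimer bis-phenol | Oc1c(Br)cc2c(c1)O[C@H](c1ccc3OC(c4ccccc4)(c4ccccc4)Oc3c1)[C@@H](OCc1ccccc1)[C@H]2c1cc2c(cc1O)O[C@H](c1ccc3OC(c4ccccc4)(c4ccccc4)Oc3c1)[C@@H](OCc1ccccc1)[C@@H]2c1cc2c(cc1OCc1ccccc1)O[C@H](c1ccc(OCc3ccccc3)c(OCc3ccccc3)c1)[C@@H](OCc1ccccc1)C2=O
F4 | step 9 | 4-benzylthio ether of 15 (C4 unassigned) | Brc1cc2c(cc1O[Si](C(C)C)(C(C)C)C(C)C)O[C@H](c1ccc3OC(c4ccccc4)(c4ccccc4)Oc3c1)[C@@H](OCc1ccccc1)C2SCc1ccccc1
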